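**Plan**

1. Retrosynthesis: the C5 ketone, the C6 acetate, both tiglates and the side-chain epoxide are late oxidation and acylation events. The central cut is the bond between the alkene carbon that carries the ring and the =CH2 group (C7) and the acyloxy carbinol carbon next to it (C8). This gives a ring alkenyl triflate and 4-methylpent-3-enal.
2. Enabling feature: C7–C8 is the sp2–carbinol bond of a 2-substituted allylic alcohol, the retron of a Ni/Cr alkenyl–aldehyde coupling. The alkenyl triflate is the enol form of an acetyl group on C1, and a cis 1-acetyl-2-hydroxy pair is an opened isoxazoline.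
3. Ring origin: the six ring carbons, the C4 methyl and the C5/C6 oxygens are bought as the toluene cis-dihydrodiol. No carbocycle is built; the isoxazoline is a temporary ring.
4. Forward order: acetonide, nitrile oxide cycloaddition on C1=C2, N–O cleavage, hydroxyl-directed epoxidation of C3=C4, enol triflate, fragment coupling, tiglates, acetonide removal, side-chain epoxidation, C6 acetate, C5 ketone.
5. Stereochemistry: C6 is bought. C1 and C2 (cycloaddition anti to the acetonide) and C3 and C4 (epoxidation syn to C2–OH) are relayed from it. C8 is set by a chiral chromium catalyst and C10 by the Shi ketone.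

Key step: step 8

Remark (assumption): the toluene cis-dihydrodiol 1, produced by whole-cell dioxygenase oxidation of toluene, is taken as a purchasable material; the two 2-methylbut-2-enoates of the target are (E), i.e. tiglates.

Locants used below: ring C1 (side chain), C2 (tigloyloxy), C3/C4 (epoxide, methyl on C4), C5 (ketone), C6 (acetoxy); side chain C7 (alkene carbon bearing =CH2), C8 (acyloxy carbinol), C9 (CH2), C10/C11 (epoxide). The β face carries the C6 oxygen (and the C5 oxygen before oxidation); the α face carries the C1 side chain, the C2 oxygen and the C3/C4 epoxide oxygen. In these locants the target is 1R,2S,3S,4S,6S,8S,10R.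

**Route**

Step 1
Reactants: 1 (1S,2R)-3-methylcyclohexa-3,5-diene-1,2-diol
Product: 2 (3aR,7aS)-2,2,4-trimethyl-3a,7a-dihydro-1,3-benzodioxole
Conditions: 2,2-dimethoxypropane, p-TsOH·H2O (cat.), acetone, 0 °C, 20 min; Et3N quench; used promptly
Reagents that add atoms: 2,2-dimethoxypropane, COC(C)(C)OC
Why: Acid-catalysed acetonide formation (transketalisation) on a cis-1,2-diol is fast at 0 °C and outruns acid-induced dehydration of the dihydrodiol to the phenol; no stereocentre is touched.

Step 2
Reactants: 2 (3aR,7aS)-2,2,4-trimethyl-3a,7a-dihydro-1,3-benzodioxole; 3 nitroethane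
Product: 5 tricyclic isoxazoline (3-methyl-2-isoxazoline cis-fused across C1–C2 on the α face), via acetonitrile oxide 4 (not isolated)
Conditions: PhNCO, Et3N (cat.), toluene, rt
Reagents that add atoms: none
Why: Nitrile oxide 1,3-dipolar cycloaddition (dipole by dehydration of the nitroalkane): the dipole should choose the cis-disubstituted C1=C2 bond over the trisubstituted C3=C4 bond, place its oxygen on the diene-internal carbon C2 and its carbon on the terminus C1 as is usual for conjugated dienes, and approach anti to the acetonide, so that C1 and C2 are set cis to each other and trans to the C6 oxygen in one event.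

Step 3
Reactants: 5 tricyclic isoxazoline
Product: 7 cis β-hydroxy ketone (1α-acetyl, 2α-hydroxy, C3=C4 alkene, C5/C6 acetonide), via hydroxy imine 6 (not isolated)
Conditions: H2 (1 atm), Raney Ni, B(OH)3, MeOH–H2O (5:1), rt
Reagents that add atoms: water, O
Why: Hydrogenolysis of the isoxazoline N–O bond and hydrolysis of the β-hydroxy imine in the boric acid buffer (isoxazoline as masked aldol) should release the cis β-hydroxy methyl ketone without epimerisation at C1, dehydration or reduction of the hindered trisubstituted alkene.

Step 4
Reactants: 7 cis β-hydroxy ketone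
Product: 8 3α,4α-epoxy alcohol
Conditions: VO(acac)2 (5 mol %), t-BuOOH, CH2Cl2, 0 °C to rt
Reagents that add atoms: tert-butyl hydroperoxide, CC(C)(C)OO
Why: Hydroxyl-directed vanadium-catalysed epoxidation of a cyclic allylic alcohol delivers oxygen to the face of the C2 hydroxyl, which is also the face anti to the acetonide, so C3 and C4 are both set as the cis (α) epoxy alcohol by two reinforcing substrate effects.

Step 5
Reactants: 8 3α,4α-epoxy alcohol
Product: 9 C2 triethylsilyl ether of 8
Conditions: Et3SiCl, imidazole, DMAP (cat.), DMF, 0 °C to rt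
Reagents that add atoms: chlorotriethylsilane, CC[Si](Cl)(CC)CC
Why: Silyl ether formation masks the C2 hydroxyl so that the next step forms only the ketone enolate, and the mild imidazole conditions leave the epoxide and the β-oxygenated ketone intact.

Step 6
Reactants: 9 C2 triethylsilyl ether
Product: 11 enol triflate (C1 bears a 1-(trifluoromethanesulfonyloxy)ethenyl group), via potassium enolate 10 (not isolated)
Conditions: KHMDS, THF, −78 °C; then PhNTf2, −78 to −20 °C
Reagents that add atoms: N-phenylbis(trifluoromethanesulfonimide), FC(F)(F)S(=O)(=O)N(c1ccccc1)S(=O)(=O)C(F)(F)F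
Why: Kinetic enolisation of the methyl ketone occurs at the unhindered methyl group and not at the tertiary C1–H, and O-sulfonylation (enol triflate synthesis) fixes the 1,1-disubstituted alkene; the terminal enolate cannot expel the C2 or C6 oxygen and C1 is not epimerised.

Step 7
Reactants: 12 4-methylpent-3-en-1-ol
Product: 13 4-methylpent-3-enal
Conditions: Dess–Martin periodinane, CH2Cl2, 0 °C to rt; used at once as a solution
Reagents that add atoms: none
Why: Dess–Martin oxidation of the primary alcohol under neutral conditions gives the β,γ-unsaturated aldehyde without migration of the double bond into conjugation.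

Step 8
Reactants: 11 enol triflate; 13 4-methylpent-3-enal
Product: 15 (8S)-allylic alcohol (C1 bears the 3-hydroxy-6-methylhepta-1,5-dien-2-yl chain), via alkenylchromium 14 (not isolated)
Conditions: CrCl2 (10 mol %), chiral 2-(oxazolin-2-yl)aryl methanesulfonamide ligand (12 mol %, antipode for Re-face addition), 1,8-bis(dimethylamino)naphthalene (12 mol %), NiCl2(2,9-dimethyl-1,10-phenanthroline) (2 mol %), Mn powder, LiCl, Cp2ZrCl2, MeCN, rt; aqueous work-up
Reagents that add atoms: none
Why: Zerovalent nickel inserts into the alkenyl C–OTf bond of 11, the alkenyl group passes to trivalent chromium carrying the chiral sulfonamide ligand (14), this adds to the carbonyl of 13 through a chromium-bound transition state, Cp2ZrCl2 frees the alkoxide from chromium and Mn returns chromium to the divalent state. The closest known reaction type is the catalytic asymmetric Nozaki–Hiyama–Kishi coupling of 2-substituted alkenyl halides and triflates with aldehydes to give 2-substituted allylic alcohols. No ring is closed. The one new stereocentre, C8, is set by the catalyst: the ligand antipode that directs the alkenyl group to the Re face of the aldehyde gives 8S, and the nearest ring stereocentre (C1) sits on the nucleophile without a chelating group, so it should only modulate that choice. The step needs chemoselectivity for the aldehyde over epoxide, acetonide and silyl ether, which the mild, non-basic alkenylchromium secures, and it needs the β,γ-unsaturated aldehyde not to enolise, which neutral conditions and Cp2ZrCl2 in place of a silyl chloride secure. The alkenyl metal has no leaving group β to the metal (the C2 and C6 oxygens are γ), so it cannot collapse to an allene.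

Step 9
Reactants: 15 (8S)-allylic alcohol
Product: 16 C2,C8-diol
Conditions: Bu4NF, THF, 0 °C
Reagents that add atoms: none
Why: Fluoride cleavage of the triethylsilyl ether frees the C2 hydroxyl; its alkoxide is cis to the epoxide and cannot undergo Payne rearrangement, and the acetonide is inert.

Step 10
Reactants: 16 C2,C8-diol
Product: 17 C2,C8-bis-tiglate
Conditions: tiglic acid, 2,4,6-trichlorobenzoyl chloride, Et3N, toluene, rt; then 16, DMAP, 60 °C
Reagents that add atoms: tiglic acid, OC(=O)/C(C)=C/C
Why: Yamaguchi esterification through the mixed anhydride acylates both hindered secondary alcohols, and since the (E)-2-methylbut-2-enoate is the stable geometry no isomerisation is to be feared; no stereocentre is touched.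

Step 11
Reactants: 17 C2,C8-bis-tiglate
Product: 18 C5,C6-diol
Conditions: AcOH–H2O (4:1), 40 °C
Reagents that add atoms: none
Why: Acid hydrolysis of the cis-fused acetonide should precede opening of the ring epoxide, because that epoxide is flanked by an acyloxy carbon and an alkoxy carbon that disfavour its ionisation and the cis C2 ester cannot attack it from the rear; the acid-labile side-chain epoxide is not yet present.

Step 12
Reactants: 18 C5,C6-diol
Product: 19 (10R)-10,11-epoxide of 18
Conditions: Shi ketone (D-fructose-derived, 30 mol %), Oxone (2KHSO5·KHSO4·K2SO4), K2CO3, Bu4NHSO4 (cat.), MeCN–CH2(OMe)2 / aq. Na2B4O7 buffer (pH 10.5), 0 °C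
Reagents that add atoms: potassium peroxymonosulfate (active component of Oxone), [K+].[O-]S(=O)(=O)OO
Why: Shi asymmetric epoxidation: the chiral dioxirane oxidises the electron-rich trisubstituted side-chain alkene in preference to the hindered 1,1-disubstituted alkene and the electron-poor tiglate alkenes, and the spiro transition state of the D-fructose-derived ketone should give the (R)-configured 2,2-dimethyl-3-alkyloxirane at C10 under catalyst control.

Step 13
Reactants: 19 (10R)-10,11-epoxide
Product: 20 C6 monoacetate (C5 hydroxyl free)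
Conditions: AcCl (1.05 equiv), 2,4,6-collidine, CH2Cl2, −78 to −40 °C
Reagents that add atoms: acetyl chloride, CC(Cl)=O
Why: Selective monoacylation of a cis-1,2-diol: the equatorial C6 hydroxyl should react much faster than the pseudoaxial C5 hydroxyl, which is neopentyl-like next to the quaternary epoxide carbon C4; no stereocentre is touched.

Step 14
Reactants: 20 C6 monoacetate
Product: 21 target CNP0407453.3
Conditions: Dess–Martin periodinane, NaHCO3, CH2Cl2, 0 °C to rt
Reagents that add atoms: none
Why: Dess–Martin oxidation of the hindered secondary alcohol under bicarbonate-buffered, non-basic conditions gives the C5 ketone without epimerising the α-acetoxy centre C6, migrating the acetate or opening either epoxide.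

**Compound list**

1 | (1S,2R)-3-methylcyclohexa-3,5-diene-1,2-diol (toluene cis-dihydrodiol) | CC1=CC=C[C@H](O)[C@@H]1O | starting material
2 | (3aR,7aS)-2,2,4-trimethyl-3a,7a-dihydro-1,3-benzodioxole | CC1=CC=C[C@@H]2OC(C)(C)O[C@H]12 | intermediate
3 | nitroethane | CC[N+](=O)[O-] | starting material
4 | acetonitrile oxide | CC#[N+][O-] | intermediate (not isolated)
5 | tricyclic isoxazoline: C=N carbon on C1 and ring oxygen on C2, both α; C3=C4 alkene; C5/C6 acetonide β | CC1=C[C@H]2ON=C(C)[C@H]2[C@@H]2OC(C)(C)O[C@H]12 | intermediate
6 | β-hydroxy imine: 1α-(1-iminoethyl), 2α-hydroxy | CC1=C[C@@H](O)[C@@H](C(C)=N)[C@@H]2OC(C)(C)O[C@H]12 | intermediate (not isolated)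
7 | cis β-hydroxy ketone: 1α-acetyl, 2α-hydroxy, C3=C4 alkene, C5/C6 acetonide | CC1=C[C@@H](O)[C@@H](C(C)=O)[C@@H]2OC(C)(C)O[C@H]12 | intermediate
8 | 3α,4α-epoxy alcohol: 1α-acetyl, 2α-hydroxy, C5/C6 acetonide | C[C@]12O[C@H]1[C@@H](O)[C@@H](C(C)=O)[C@@H]1OC(C)(C)O[C@H]21 | intermediate
9 | C2 triethylsilyl ether of 8 | C[C@]12O[C@H]1[C@@H](O[Si](CC)(CC)CC)[C@@H](C(C)=O)[C@@H]1OC(C)(C)O[C@H]21 | intermediate
10 | potassium enolate of 9 (terminal, at the methyl group) | C[C@]12O[C@H]1[C@@H](O[Si](CC)(CC)CC)[C@@H](C(=C)[O-])[C@@H]1OC(C)(C)O[C@H]21.[K+] | intermediate (not isolated)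
11 | enol triflate: C1 bears 1-(trifluoromethanesulfonyloxy)ethenyl | C[C@]12O[C@H]1[C@@H](O[Si](CC)(CC)CC)[C@@H](C(=C)OS(=O)(=O)C(F)(F)F)[C@@H]1OC(C)(C)O[C@H]21 | intermediate
12 | 4-methylpent-3-en-1-ol | CC(C)=CCCO | starting material
13 | 4-methylpent-3-enal | CC(C)=CCC=O | intermediate
14 | alkenylchromium dichloride from 11 (trivalent chromium; chiral ligand not drawn) | C[C@]12O[C@H]1[C@@H](O[Si](CC)(CC)CC)[C@@H](C(=C)[Cr](Cl)Cl)[C@@H]1OC(C)(C)O[C@H]21 | intermediate (not isolated)
15 | (8S)-allylic alcohol: C1 bears CH2=C–CH(OH)–CH2–CH=CMe2; C2 OSiEt3; 3α,4α-epoxide; C5/C6 acetonide | C[C@]12O[C@H]1[C@@H](O[Si](CC)(CC)CC)[C@@H](C(=C)[C@@H](O)CC=C(C)C)[C@@H]1OC(C)(C)O[C@H]21 | intermediate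
16 | C2,C8-diol | C[C@]12O[C@H]1[C@@H](O)[C@@H](C(=C)[C@@H](O)CC=C(C)C)[C@@H]1OC(C)(C)O[C@H]21 | intermediate
17 | C2,C8-bis-tiglate, C5/C6 acetonide | C[C@]12O[C@H]1[C@@H](OC(=O)/C(C)=C/C)[C@@H](C(=C)[C@@H](OC(=O)/C(C)=C/C)CC=C(C)C)[C@@H]1OC(C)(C)O[C@H]21 | intermediate
18 | C5β,C6β-diol, C2,C8-bis-tiglate | C[C@]12O[C@H]1[C@@H](OC(=O)/C(C)=C/C)[C@@H](C(=C)[C@@H](OC(=O)/C(C)=C/C)CC=C(C)C)[C@H](O)[C@@H]2O | intermediate
19 | (10R)-10,11-epoxide of 18 | C[C@]12O[C@H]1[C@@H](OC(=O)/C(C)=C/C)[C@@H](C(=C)[C@@H](OC(=O)/C(C)=C/C)C[C@H]1OC1(C)C)[C@H](O)[C@@H]2O | intermediate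
20 | C6 acetate of 19 (C5 hydroxyl free) | C[C@]12O[C@H]1[C@@H](OC(=O)/C(C)=C/C)[C@@H](C(=C)[C@@H](OC(=O)/C(C)=C/C)C[C@H]1OC1(C)C)[C@H](OC(C)=O)[C@@H]2O | intermediate
21 | CNP0407453.3 | C=C([C@@H]1[C@H](OC(=O)/C(C)=C/C)[C@@H]2O[C@]2(C)C(=O)[C@H]1OC(C)=O)[C@H](C[C@H]1OC1(C)C)OC(=O)/C(C)=C/C | target

**Step count and risks**

Total step count: 14. Longest linear sequence: 13 steps (steps 1–6 and 8–14, from 1).

Steps most likely to fail:

Step 8. The catalyst's facial preference at the aldehyde may be opposed or overridden by the bulky chiral alkenyl partner, giving poor selectivity at C8. The fallback sets the carbinol centre by reduction instead of by C–C bond formation. It sets out from 11 and 13, which are coupled with the same CrCl2/NiCl2/Mn/Cp2ZrCl2 system without chiral ligand to give 15 mixed with its C8 epimer F4. The mixture is oxidised (Dess–Martin periodinane, NaHCO3, CH2Cl2) to the single enone F5. This is reduced with (R)-2-methyl-CBS-oxazaborolidine and catecholborane (toluene, −78 °C), the alkenyl group acting as the larger substituent, and the sequence comes back to the route at 15.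

Step 2. The dipole may lose site or orientation control (attack on the trisubstituted alkene, mixed regiochemistry), or Diels–Alder dimerisation of diene 2 may outrun the cycloaddition. The fallback uses a halogen as a removable control element. It sets out one stage earlier, in place of 1, from commercial (1S,2S)-3-bromocyclohexa-3,5-diene-1,2-diol F1. This is converted as in step 1 into its acetonide F2, in which the bromine deactivates and shields the neighbouring double bond. The cycloaddition of step 2 then gives bromo isoxazoline F3, and Suzuki methylation (trimethylboroxine, Pd(dppf)Cl2, K2CO3, dioxane–H2O, 90 °C) brings the sequence back to the route at 5.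

Step 13. The two secondary hydroxyls may not be discriminated well enough in the acylation, or the acetyl group may migrate between the cis oxygens before the oxidation. The fallback oxidises first and acetylates second. It sets out from 19, which is converted with Bu2SnO (toluene, reflux, water removal) into the dibutylstannylene acetal F6. Brominolysis with N-bromosuccinimide (CHCl3, rt) oxidises the pseudoaxial C5 carbinol of the cis-diol and gives hydroxy ketone F7. Acetylation of the one remaining hydroxyl (Ac2O, pyridine, DMAP cat., 0 °C) comes back to the route at 21, skipping 20.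

**Further compounds**

F1 | step 2 | (1S,2S)-3-bromocyclohexa-3,5-diene-1,2-diol | BrC1=CC=C[C@H](O)[C@@H]1O
F2 | step 2 | (3aS,7aS)-4-bromo-2,2-dimethyl-3a,7a-dihydro-1,3-benzodioxole | BrC1=CC=C[C@@H]2OC(C)(C)O[C@H]12
F3 | step 2 | bromo isoxazoline (C4 bromine in place of the methyl group of 5) | BrC1=C[C@H]2ON=C(C)[C@H]2[C@@H]2OC(C)(C)O[C@H]12
F4 | step 8 | (8R) epimer of 15 | C[C@]12O[C@H]1[C@@H](O[Si](CC)(CC)CC)[C@@H](C(=C)[C@H](O)CC=C(C)C)[C@@H]1OC(C)(C)O[C@H]21
F5 | step 8 | C8 ketone (enone) from 15 and F4 | C[C@]12O[C@H]1[C@@H](O[Si](CC)(CC)CC)[C@@H](C(=C)C(=O)CC=C(C)C)[C@@H]1OC(C)(C)O[C@H]21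
F6 | step 13 | C5,C6-O-dibutylstannylene acetal of 19 | C[C@]12O[C@H]1[C@@H](OC(=O)/C(C)=C/C)[C@@H](C(=C)[C@@H](OC(=O)/C(C)=C/C)C[C@H]3OC3(C)C)[C@@H]1O[Sn](CCCC)(CCCC)O[C@H]21
F7 | step 13 | C5 ketone with free C6 hydroxyl | C[C@]12O[C@H]1[C@@H](OC(=O)/C(C)=C/C)[C@@H](C(=C)[C@@H](OC(=O)/C(C)=C/C)C[C@H]1OC1(C)C)[C@H](O)C2=O
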